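**Retrosynthetic overview**

1. The target, epioritin-(4β→6)-epioritin-(4β→6)-epioritin-4α-ol, comes from a benzyl-protected, bromine-capped trimer by deacetylation and hydrogenolysis; the trimer comes from two successive C4→C6 Friedel–Crafts couplings, lower plus middle unit first, then the upper unit, each setting C4 trans to the 3-O substituent.
2. All three units derive from one monomer, tetra-O-benzyl-teracacidin 15: as nucleophile (4-acetate 16), as electrophile (4-benzylthio ether 17) and as capped electrophile (6-bromo-4-benzylthio ether 19).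
3. 15 comes from an asymmetric all-cis hydrogenation of the flat flavonol ether 13, which sets C2, C3 and C4 of ring C together.
4. 13 comes from a one-pot [3+3] annulation of 2-fluoroaroyl chloride 5 (ring A plus C4) with α-benzyloxy ketone 10 (ring B plus C2, C3 and O1): C3–C4 by enolate C-acylation, O1–C8a by SNAr of fluoride; ring C is the only ring built, once, on purchased rings A and B.
5. Enabling feature: in ring C, O1/C3 (across C2) and C8a/C4 (across C4a) are both 1,3-related, so at the flavonol oxidation level O1–C2=C3 is a ketone enolate and F–C8a=C4a–C4(=O) a vinylogous acyl fluoride; the all-cis C2/C3/C4 triad of the terminal unit is the syn-hydrogenation retron of that flavonol.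

Key step: step 6

Assumption: the target is read as three (2R,3R)-2,3-cis units with both interflavan bonds 3,4-trans (4β) and the terminal 4-OH 3,4-cis (4α); compounds 1, 6, 8 and the named reagents are taken as commercial.

**Route**

Step 1
Reactants: 1 3-fluorocatechol (3-fluorobenzene-1,2-diol)
Product: 2 1,2-bis(benzyloxy)-3-fluorobenzene
Conditions: BnBr (2.2 equiv), K2CO3 (2.5 equiv), DMF, 60 °C
Reagents that add atoms: benzyl bromide, BrCc1ccccc1
Why: Williamson ether synthesis alkylates both phenols; no stereocenter is involved.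

Step 2
Reactants: 2 1,2-bis(benzyloxy)-3-fluorobenzene
Product: 4 3,4-bis(benzyloxy)-2-fluorobenzoic acid, via aryllithium 3 (not isolated)
Conditions: LiTMP (lithium 2,2,6,6-tetramethylpiperidide, 1.2 equiv), THF, −78 °C; then CO2 (gas), −78 °C to rt; 1 M HCl work-up
Reagents that add atoms: carbon dioxide, O=C=O
Why: Directed ortho-metalation: fluorine is the strongest acidifying group on the ring, so the hindered amide base should remove the hydrogen next to F rather than the one next to OBn or a benzylic hydrogen, and the aryllithium is carboxylated.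

Step 3
Reactants: 4 3,4-bis(benzyloxy)-2-fluorobenzoic acid
Product: 5 3,4-bis(benzyloxy)-2-fluorobenzoyl chloride
Conditions: (COCl)2 (1.5 equiv), DMF (cat.), CH2Cl2, 0 °C to rt
Reagents that add atoms: oxalyl chloride, ClC(=O)C(Cl)=O
Why: Acid chloride formation through the Vilsmeier-type chloroiminium catalyst; benzyl ethers and the aryl fluoride are untouched.

Step 4
Reactants: 6 benzyloxyacetyl chloride
Product: 7 2-(benzyloxy)-N-methoxy-N-methylacetamide
Conditions: MeNHOMe·HCl (1.1 equiv), Et3N (2.2 equiv), CH2Cl2, 0 °C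
Reagents that add atoms: N,O-dimethylhydroxylamine hydrochloride, CNOC.Cl
Why: Schotten–Baumann-type N-acylation gives the Weinreb amide.

Step 5
Reactants: 8 1-(benzyloxy)-4-bromobenzene; 7 2-(benzyloxy)-N-methoxy-N-methylacetamide
Product: 10 2-(benzyloxy)-1-[4-(benzyloxy)phenyl]ethan-1-one, via Grignard reagent 9 (not isolated)
Conditions: Mg (1.2 equiv), THF, reflux; then 7, THF, 0 °C; 1 M HCl work-up
Reagents that add atoms: none
Why: Weinreb ketone synthesis: the chelated tetrahedral adduct of the Grignard reagent survives until work-up, so addition stops at the ketone.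

Step 6
Reactants: 10 2-(benzyloxy)-1-[4-(benzyloxy)phenyl]ethan-1-one; 5 3,4-bis(benzyloxy)-2-fluorobenzoyl chloride
Product: 13 3,7,8-tris(benzyloxy)-2-[4-(benzyloxy)phenyl]-4H-chromen-4-one, via lithium enolate 11 (not isolated), via lithium diketonate 12 (not isolated)
Conditions: LiHMDS (LiN(SiMe3)2, 2.5 equiv), THF, −78 °C; then 5, −78 to 0 °C; then DMF co-solvent, 80 °C
Reagents that add atoms: none
Why: The chelated lithium (Z)-enolate 11 is acylated at carbon C3 by acid chloride 5 (Claisen-type C-acylation; any enol ester from O-acylation is itself an acyl donor and is returned to the C-acylated product by the excess enolate), and the second equivalent of base converts the 1,3-diketone into diketonate 12. On warming in THF/DMF the enolate oxygen on C2 (the future O1) adds to C8a, ipso to fluorine and ortho to the C4 carbonyl, and the Meisenheimer adduct expels fluoride (intramolecular SNAr), so C3–C4 and O1–C8a are made in one flask. The closest known reaction type is the one-pot C-acylation/SNAr cyclisation of 2-halobenzoyl chlorides with enolates or enamines to chromones, flavones and 4-quinolones (Grohe–Heitzer-type cyclisation), including cases where the displaced fluoride is flanked by an alkoxy group. Ring C closes as a six-membered ring by attack of oxygen on the sp2 carbon C8a (6-endo-trig with respect to the C8a=C4a bond that relays the charge to the C4 carbonyl), followed by loss of fluoride to the aromatic 4-pyranone. No stereocenter is formed: the step delivers the flat C2=C3 enol ether whose syn hydrogenation in step 7 sets C2, C3 and C4 together. The selectivities needed are C- over O-acylation (lithium chelate plus thermodynamic funnelling to the diketonate) and O- over C-arylation with loss of fluoride only, secured by geometry (only the oxygen on C2 reaches C8a through a six-membered transition state, attack by C3 would give a four-membered ring) and by fluorine on C8a being the only leaving group activated by the C4 carbonyl.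

Step 7
Reactants: 13 3,7,8-tris(benzyloxy)-2-[4-(benzyloxy)phenyl]-4H-chromen-4-one
Product: 15 (2R,3R,4R)-3,7,8-tris(benzyloxy)-2-[4-(benzyloxy)phenyl]chroman-4-ol, via cis-flavanone 14 (not isolated)
Conditions: H2 (100 bar), Ru(cod)(2-methylallyl)2 (5 mol%), SINpEt·HBF4 (1,3-bis[1-(1-naphthyl)ethyl]imidazolinium tetrafluoroborate, 10 mol%, antipode chosen for 2R), KOtBu (12 mol%), toluene, 40 °C
Reagents that add atoms: none
Why: Proposed new method: a chiral ruthenium bis(N-heterocyclic carbene) catalyst formed in situ should add H2 syn to one enantioface of the C2=C3 enol-ether bond of 13 to give the 2,3-cis flavanone 14 (2-aryl and 3-OBn on the same face) and then hydrogenate its C4 ketone from the open face opposite to both substituents, so that the 4-OH ends cis to them and the all-cis (2R,3R,4R) triad arises from ligand control (C2, C3) and substrate control (C4); the closest known reaction type is the Ru–NHC-catalysed asymmetric hydrogenation of flavones and chromones to cis-flavan-4-ols (related: asymmetric transfer hydrogenation of isoflavones to cis-isoflavan-4-ols), which has not been shown for a 3-alkoxy-substituted, tetrasubstituted chromone double bond, and the ligand antipode giving 2R is to be assigned in the first experiment.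

Step 8
Reactants: 15 (2R,3R,4R)-3,7,8-tris(benzyloxy)-2-[4-(benzyloxy)phenyl]chroman-4-ol
Product: 16 (2R,3S,4R)-3,7,8-tris(benzyloxy)-2-[4-(benzyloxy)phenyl]chroman-4-yl acetate (all-cis)
Conditions: Ac2O (3 equiv), DMAP (0.1 equiv), pyridine, rt
Reagents that add atoms: acetic anhydride, CC(=O)OC(C)=O
Why: DMAP-catalysed acylation of the secondary benzylic alcohol; the ester makes O4 non-nucleophilic and inert to the later silver activation, and no stereocenter is touched (the C3 descriptor changes by priority only).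

Step 9
Reactants: 15 (2R,3R,4R)-3,7,8-tris(benzyloxy)-2-[4-(benzyloxy)phenyl]chroman-4-ol
Product: 17 (2R,3S,4S)-3,7,8-tris(benzyloxy)-2-[4-(benzyloxy)phenyl]-4-(benzylsulfanyl)chromane (2,3-cis-3,4-trans)
Conditions: BnSH (5 equiv), BF3·OEt2 (0.2 equiv), 4 Å MS, CH2Cl2, −40 to 0 °C
Reagents that add atoms: benzyl mercaptan (phenylmethanethiol), SCc1ccccc1
Why: Acid-catalysed SN1 thiolysis through the C4 benzylic cation stabilised by O1 and 7-OBn, trapped by the excess thiol anti to the 3-OBn group (3,4-trans); the C4 configuration is lost again in the coupling and is therefore not critical.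

Step 10
Reactants: 15 (2R,3R,4R)-3,7,8-tris(benzyloxy)-2-[4-(benzyloxy)phenyl]chroman-4-ol
Product: 18 (2R,3R,4R)-6-bromo-3,7,8-tris(benzyloxy)-2-[4-(benzyloxy)phenyl]chroman-4-ol
Conditions: NBS (1.0 equiv), CH2Cl2, −40 to 0 °C, dark
Reagents that add atoms: N-bromosuccinimide, O=C1CCC(=O)N1Br
Why: Electrophilic aromatic bromination should occur at C6, the ring A position ortho to 7-OBn and para to O1 (doubly activated), in preference to C5 and to ring B (each activated by one oxygen only).

Step 11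
Reactants: 18 (2R,3R,4R)-6-bromo-3,7,8-tris(benzyloxy)-2-[4-(benzyloxy)phenyl]chroman-4-ol
Product: 19 (2R,3S,4S)-6-bromo-3,7,8-tris(benzyloxy)-2-[4-(benzyloxy)phenyl]-4-(benzylsulfanyl)chromane
Conditions: BnSH (5 equiv), BF3·OEt2 (0.2 equiv), 4 Å MS, CH2Cl2, −40 to 0 °C
Reagents that add atoms: benzyl mercaptan (phenylmethanethiol), SCc1ccccc1
Why: Same SN1 thiolysis as in step 9, the thiol adding anti to 3-OBn; the C6 bromine blocks the only strongly nucleophilic ring position of this electrophile.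

Step 12
Reactants: 16 (2R,3S,4R)-3,7,8-tris(benzyloxy)-2-[4-(benzyloxy)phenyl]chroman-4-yl acetate (3 equiv, excess recovered); 17 (2R,3S,4S)-3,7,8-tris(benzyloxy)-2-[4-(benzyloxy)phenyl]-4-(benzylsulfanyl)chromane
Product: 20 4-O-acetyl-octa-O-benzyl-epioritin-(4β→6)-epioritin-4α-ol (C4 of the flavanyl unit from 17 bonded 3,4-trans to C6 of 16)
Conditions: AgBF4 (1.5 equiv), 2,6-di-tert-butyl-4-methylpyridine (1.2 equiv), 4 Å MS, CH2Cl2/THF, −40 to 0 °C
Reagents that add atoms: none
Why: Friedel–Crafts-type (SN1) interflavan coupling: silver ion abstracts the benzylthio group of 17, and the C4 cation is attacked by C6 of 16 (ortho to 7-OBn, para to O1) on the face anti to the 3-OBn and 2-aryl groups, which sets the new C4 stereocenter 3,4-trans (4β), while the 4-acetate of 16 is inert to the thiophilic promoter, blocks O-alkylation, and the excess of 16 suppresses chain growth.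

Step 13
Reactants: 20 4-O-acetyl-octa-O-benzyl-epioritin-(4β→6)-epioritin-4α-ol; 19 (2R,3S,4S)-6-bromo-3,7,8-tris(benzyloxy)-2-[4-(benzyloxy)phenyl]-4-(benzylsulfanyl)chromane (1.3 equiv)
Product: 21 4-O-acetyl-6-bromo-dodeca-O-benzyl-epioritin-(4β→6)-epioritin-(4β→6)-epioritin-4α-ol (bromine on C6 of the upper unit, acetate on C4 of the lower unit)
Conditions: AgBF4 (1.5 equiv), 2,6-di-tert-butyl-4-methylpyridine (1.2 equiv), 4 Å MS, CH2Cl2/THF, −40 to 0 °C
Reagents that add atoms: none
Why: The same silver-promoted Friedel–Crafts coupling, now at C6 of the upper flavanyl unit of 20, the only unhindered doubly activated ring position left; the bromine of 19 prevents self-condensation and growth beyond the trimer, and attack anti to 3-OBn sets C4 of the new upper unit 3,4-trans (4β).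

Step 14
Reactants: 21 4-O-acetyl-6-bromo-dodeca-O-benzyl-epioritin-(4β→6)-epioritin-(4β→6)-epioritin-4α-ol
Product: 22 6-bromo-dodeca-O-benzyl-epioritin-(4β→6)-epioritin-(4β→6)-epioritin-4α-ol (free 4α-OH on the lower unit)
Conditions: K2CO3 (0.3 equiv), MeOH/THF (1:1), rt
Reagents that add atoms: none
Why: Base-catalysed transesterification (Zemplén-type methanolysis) removes the acetate with retention at C4, since only the acyl C–O bond is broken.

Step 15
Reactants: 22 6-bromo-dodeca-O-benzyl-epioritin-(4β→6)-epioritin-(4β→6)-epioritin-4α-ol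
Product: 23 epioritin-(4β→6)-epioritin-(4β→6)-epioritin-4α-ol (target, CNP0140823.1)
Conditions: H2 (1 atm), Pd(OH)2/C, NaHCO3 (1.1 equiv), THF/MeOH/H2O, rt
Reagents that add atoms: none
Why: Catalytic hydrogenolysis should cleave the twelve benzyl ethers and the aryl bromide in one operation, the bicarbonate taking up HBr so that the benzylic 4-OH and the interflavan bonds are not ionised; no stereocenter is touched.

**Compound list**

1 | 3-fluorocatechol | Oc1cccc(F)c1O | starting material
2 | 1,2-bis(benzyloxy)-3-fluorobenzene | Fc1cccc(OCc2ccccc2)c1OCc1ccccc1 | intermediate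
3 | [3,4-bis(benzyloxy)-2-fluorophenyl]lithium | [Li]c1ccc(OCc2ccccc2)c(OCc2ccccc2)c1F | intermediate
4 | 3,4-bis(benzyloxy)-2-fluorobenzoic acid | OC(=O)c1ccc(OCc2ccccc2)c(OCc2ccccc2)c1F | intermediate
5 | 3,4-bis(benzyloxy)-2-fluorobenzoyl chloride | ClC(=O)c1ccc(OCc2ccccc2)c(OCc2ccccc2)c1F | intermediate
6 | benzyloxyacetyl chloride | ClC(=O)COCc1ccccc1 | starting material
7 | 2-(benzyloxy)-N-methoxy-N-methylacetamide | CON(C)C(=O)COCc1ccccc1 | intermediate
8 | 1-(benzyloxy)-4-bromobenzene | Brc1ccc(OCc2ccccc2)cc1 | starting material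
9 | [4-(benzyloxy)phenyl]magnesium bromide | Br[Mg]c1ccc(OCc2ccccc2)cc1 | intermediate
10 | 2-(benzyloxy)-1-[4-(benzyloxy)phenyl]ethan-1-one | O=C(COCc1ccccc1)c1ccc(OCc2ccccc2)cc1 | intermediate
11 | lithium (Z)-enolate of 10 | [Li]O/C(=C\OCc1ccccc1)c1ccc(OCc2ccccc2)cc1 | intermediate
12 | lithium enolate of 2-(benzyloxy)-1-[3,4-bis(benzyloxy)-2-fluorophenyl]-3-[4-(benzyloxy)phenyl]propane-1,3-dione | [Li]O/C(c1ccc(OCc2ccccc2)cc1)=C(/OCc1ccccc1)C(=O)c1ccc(OCc2ccccc2)c(OCc2ccccc2)c1F | intermediate
13 | 3,7,8-tris(benzyloxy)-2-[4-(benzyloxy)phenyl]-4H-chromen-4-one | O=c1c(OCc2ccccc2)c(-c2ccc(OCc3ccccc3)cc2)oc2c(OCc3ccccc3)c(OCc3ccccc3)ccc12 | intermediate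
14 | (2R,3S)-3,7,8-tris(benzyloxy)-2-[4-(benzyloxy)phenyl]chroman-4-one (2,3-cis) | c1cc2c(c(OCc9ccccc9)c1OCc9ccccc9)O[C@H](c1ccc(OCc9ccccc9)cc1)[C@H](OCc9ccccc9)C2=O | intermediate
15 | (2R,3R,4R)-3,7,8-tris(benzyloxy)-2-[4-(benzyloxy)phenyl]chroman-4-ol (all-cis; tetra-O-benzyl-teracacidin) | c1cc2c(c(OCc9ccccc9)c1OCc9ccccc9)O[C@H](c1ccc(OCc9ccccc9)cc1)[C@H](OCc9ccccc9)[C@@H]2O | intermediate
16 | (2R,3S,4R)-3,7,8-tris(benzyloxy)-2-[4-(benzyloxy)phenyl]chroman-4-yl acetate (all-cis) | c1cc2c(c(OCc9ccccc9)c1OCc9ccccc9)O[C@H](c1ccc(OCc9ccccc9)cc1)[C@H](OCc9ccccc9)[C@@H]2OC(C)=O | intermediate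
17 | (2R,3S,4S)-3,7,8-tris(benzyloxy)-2-[4-(benzyloxy)phenyl]-4-(benzylsulfanyl)chromane (2,3-cis-3,4-trans) | c1cc2c(c(OCc9ccccc9)c1OCc9ccccc9)O[C@H](c1ccc(OCc9ccccc9)cc1)[C@H](OCc9ccccc9)[C@H]2SCc9ccccc9 | intermediate
18 | (2R,3R,4R)-6-bromo-3,7,8-tris(benzyloxy)-2-[4-(benzyloxy)phenyl]chroman-4-ol | Brc1cc2c(c(OCc9ccccc9)c1OCc9ccccc9)O[C@H](c1ccc(OCc9ccccc9)cc1)[C@H](OCc9ccccc9)[C@@H]2O | intermediate
19 | (2R,3S,4S)-6-bromo-3,7,8-tris(benzyloxy)-2-[4-(benzyloxy)phenyl]-4-(benzylsulfanyl)chromane | Brc1cc2c(c(OCc9ccccc9)c1OCc9ccccc9)O[C@H](c1ccc(OCc9ccccc9)cc1)[C@H](OCc9ccccc9)[C@H]2SCc9ccccc9 | intermediate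
20 | 4-O-acetyl-octa-O-benzyl-epioritin-(4β→6)-epioritin-4α-ol | c1cc2c(c(OCc9ccccc9)c1OCc9ccccc9)O[C@H](c1ccc(OCc9ccccc9)cc1)[C@H](OCc9ccccc9)[C@H]2c1cc2c(c(OCc9ccccc9)c1OCc9ccccc9)O[C@H](c1ccc(OCc9ccccc9)cc1)[C@H](OCc9ccccc9)[C@@H]2OC(C)=O | intermediate
21 | 4-O-acetyl-6-bromo-dodeca-O-benzyl-epioritin-(4β→6)-epioritin-(4β→6)-epioritin-4α-ol | c9ccccc9COc1ccc([C@H]2Oc3c(cc(Br)c(OCc9ccccc9)c3OCc9ccccc9)[C@H](c3cc4c(c(OCc9ccccc9)c3OCc9ccccc9)O[C@H](c3ccc(OCc9ccccc9)cc3)[C@H](OCc9ccccc9)[C@H]4c3cc4c(c(OCc9ccccc9)c3OCc9ccccc9)O[C@H](c3ccc(OCc9ccccc9)cc3)[C@H](OCc9ccccc9)[C@@H]4OC(C)=O)[C@H]2OCc9ccccc9)cc1 | intermediate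
22 | 6-bromo-dodeca-O-benzyl-epioritin-(4β→6)-epioritin-(4β→6)-epioritin-4α-ol | c9ccccc9COc1ccc([C@H]2Oc3c(cc(Br)c(OCc9ccccc9)c3OCc9ccccc9)[C@H](c3cc4c(c(OCc9ccccc9)c3OCc9ccccc9)O[C@H](c3ccc(OCc9ccccc9)cc3)[C@H](OCc9ccccc9)[C@H]4c3cc4c(c(OCc9ccccc9)c3OCc9ccccc9)O[C@H](c3ccc(OCc9ccccc9)cc3)[C@H](OCc9ccccc9)[C@@H]4O)[C@H]2OCc9ccccc9)cc1 | intermediate
23 | epioritin-(4β→6)-epioritin-(4β→6)-epioritin-4α-ol (CNP0140823.1) | Oc1ccc([C@H]2Oc3c(ccc(O)c3O)[C@H](c3cc4c(c(O)c3O)O[C@H](c3ccc(O)cc3)[C@H](O)[C@H]4c3cc4c(c(O)c3O)O[C@H](c3ccc(O)cc3)[C@H](O)[C@@H]4O)[C@H]2O)cc1 | target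

**Step count and risks**

Total step count: 15. Longest linear sequence: 10 steps (1, 2, 3, 6, 7, 8, 12, 13, 14, 15).

Steps most likely to fail:

Step 7 (proposed method). The tetrasubstituted 3-alkoxy double bond may not turn over, enantioface selection may be poor, or the alkoxide base may epimerise C3 of 14 before the ketone is reduced. The fallback uses known chemistry, sets out from 13 and comes back at 15. Heterogeneous hydrogenation of 13 (H2, PtO2, EtOAc, rt; platinum should leave the benzyl ethers largely intact) should give the racemic all-cis alcohol F1. Acylation with (1S)-camphanic chloride (ClC(=O)[C@@]12CC[C@@](C)(C(=O)O1)C2(C)C; DMAP, pyridine) gives the camphanate of the 2R,3R,4R alcohol F2 and the camphanate of the 2S,3S,4S alcohol F3, to be separated by chromatography or crystallisation. Methanolysis of F2 (K2CO3, MeOH/THF) returns 15 as a single enantiomer.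

Step 12 (the same concern holds for step 13). The benzylated 5-deoxy ring of 16 may be too weak a nucleophile, so that the C4 cation is lost by elimination or self-condensation, or attack may occur partly at C5. The fallback sets out from 18 and comes back at 20. Acetylation of 18 (Ac2O, DMAP, pyridine) gives the bromo acetate F4. Stannylation with hexamethylditin (Pd(PPh3)4, toluene, 100 °C) gives the 6-trimethylstannyl acetate F5. Silver-promoted reaction of F5 with 17 (AgBF4, CH2Cl2/THF, −40 °C) should then run as a regiospecific ipso-destannylation at C6, the C–Sn bond raising the nucleophilicity of that carbon and fixing the position, to give 20.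

Step 15. Hydrogenolytic loss of the benzylic 4-OH of the terminal unit (over-reduction to the flavan-3-ol), or reductive opening at C2–O1, may occur before all twelve benzyl groups are removed. The fallback sets out from 22 and comes back at 23. Oxidation of the 4-OH of 22 with Dess–Martin periodinane (NaHCO3, CH2Cl2) gives the protected trimer 4-ketone F6, which cannot be hydrogenolysed at C4. Hydrogenolysis (H2, Pd(OH)2/C, NaHCO3, THF/MeOH) gives the free phenolic trimer ketone F7. NaBH4 (MeOH, 0 °C) should then deliver hydride anti to the axial 3-OH and restore the 3,4-cis (4α) alcohol, giving 23.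

**Further compounds**

F1 | step 7 | racemic all-cis 3,7,8-tris(benzyloxy)-2-[4-(benzyloxy)phenyl]chroman-4-ol (both enantiomers) | c1cc2c(c(OCc9ccccc9)c1OCc9ccccc9)O[C@H](c1ccc(OCc9ccccc9)cc1)[C@H](OCc9ccccc9)[C@@H]2O.c1cc2c(c(OCc9ccccc9)c1OCc9ccccc9)O[C@@H](c1ccc(OCc9ccccc9)cc1)[C@@H](OCc9ccccc9)[C@H]2O
F2 | step 7 | (1S)-camphanate of the (2R,3R,4R) alcohol 15 | c1cc2c(c(OCc9ccccc9)c1OCc9ccccc9)O[C@H](c1ccc(OCc9ccccc9)cc1)[C@H](OCc9ccccc9)[C@@H]2OC(=O)[C@@]56CC[C@@](C)(C(=O)O5)C6(C)C
F3 | step 7 | (1S)-camphanate of the (2S,3S,4S) alcohol (unwanted diastereomer) | c1cc2c(c(OCc9ccccc9)c1OCc9ccccc9)O[C@@H](c1ccc(OCc9ccccc9)cc1)[C@@H](OCc9ccccc9)[C@H]2OC(=O)[C@@]56CC[C@@](C)(C(=O)O5)C6(C)C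
F4 | step 12 | (2R,3S,4R)-6-bromo-3,7,8-tris(benzyloxy)-2-[4-(benzyloxy)phenyl]chroman-4-yl acetate | Brc1cc2c(c(OCc9ccccc9)c1OCc9ccccc9)O[C@H](c1ccc(OCc9ccccc9)cc1)[C@H](OCc9ccccc9)[C@@H]2OC(C)=O
F5 | step 12 | (2R,3S,4R)-3,7,8-tris(benzyloxy)-2-[4-(benzyloxy)phenyl]-6-(trimethylstannyl)chroman-4-yl acetate | C[Sn](C)(C)c1cc2c(c(OCc9ccccc9)c1OCc9ccccc9)O[C@H](c1ccc(OCc9ccccc9)cc1)[C@H](OCc9ccccc9)[C@@H]2OC(C)=O
F6 | step 15 | 6-bromo-dodeca-O-benzyl trimer with the lower unit as flavan-4-one | c9ccccc9COc1ccc([C@H]2Oc3c(cc(Br)c(OCc9ccccc9)c3OCc9ccccc9)[C@H](c3cc4c(c(OCc9ccccc9)c3OCc9ccccc9)O[C@H](c3ccc(OCc9ccccc9)cc3)[C@H](OCc9ccccc9)[C@H]4c3cc4c(c(OCc9ccccc9)c3OCc9ccccc9)O[C@H](c3ccc(OCc9ccccc9)cc3)[C@H](OCc9ccccc9)C4=O)[C@H]2OCc9ccccc9)cc1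
F7 | step 15 | free phenolic trimer with the lower unit as 2,3-cis-3-hydroxyflavan-4-one | Oc1ccc([C@H]2Oc3c(ccc(O)c3O)[C@H](c3cc4c(c(O)c3O)O[C@H](c3ccc(O)cc3)[C@H](O)[C@H]4c3cc4c(c(O)c3O)O[C@H](c3ccc(O)cc3)[C@H](O)C4=O)[C@H]2O)cc1
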